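The numbers in the tables stem from a simulated flask from invented constants, noise included.

Time first: we ask how 3.0 d compares with the life of starting material in these flasks.

the same everywhere: free catalyst 0.31 mol%

| run | starting material | second substrate | remark | time |
|---|---|---|---|---|
| gamma | 0.010 M | 0.50 equiv | run made earlier |  |
| theta | 0.0050 M | 0.50 equiv | run made earlier |  |
| amber | 0.010 M | 0.500 equiv (in portions, 2, over 30 h) | first portion at the start, last at 30 h | 3.0 d |
| green | 0.010 M | 0.500 equiv (fed, over 30 h) | all else is in the flask from the start; the feed brings no volume worth counting | 3.0 d |
| ochre | 0.010 M | 0.500 equiv | everything together at the start | 3.0 d |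
| violet | 0.010 M (fed, over 8.0 h) | 0.500 equiv | all else is in the flask from the start; the feed brings no volume worth counting | 3.0 d |
| teal | 0.010 M (fed, over 30 h) | 0.500 equiv | all else is in the flask from the start; the feed brings no volume worth counting | 3.0 d |

gamma run (percent of the starting material charged)

| time / d | uncatalysed product / % | target / % |
|---|---|---|
| 0.833 | 70.2 | 22.9 |
| 1.67 | 73.4 | 24.9 |
| 2.50 | 72.6 | 24.2 |
| 3.00 | 74.2 | 24.4 |

theta run (percent of the starting material charged)

| time / h | uncatalysed product / % | target / % |
|---|---|---|
| 2.00 | 18.2 | 3.4 |
| 4.00 | 33.4 | 6.2 |
| 5.00 | 38.2 | 10.1 |
| 8.00 | 52.7 | 10.8 |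

(standard deviation of a reading: 0.5 percentage points)

* the flask that comes out highest in amount of uncatalysed product, in percent of the starting material charged, or "all alike" when all lie within 1.5 percentage points (amber / green / ochre / violet / teal / all alike)
* uncatalysed product at the end, in percent of the starting material charged, amber
* uncatalysed product at the end, in percent of the starting material charged, green
* uncatalysed product at the end, in percent of the starting material charged, ochre
* uncatalysed product at the end, in percent of the starting material charged, violet
* uncatalysed product at the end, in percent of the starting material charged, teal



In the theta run, uncatalysed product and target together reach 63.5% of the charge after 8.00 h. We read from this a pseudo-first-order loss of starting material, 0.126 h⁻¹, and a half-life of 5.50 h. The time 3.0 d is 13.1 such half-lives, so on that rate we ask first for ochre's end state.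

We describe the end state by the target per uncatalysed product formed, 0.329, the branching ratio (a selectivity factor). The gamma run, which has ochre's charges, reads 0.326 at its first point and 0.329 at its last. The theta run reads 0.205 at its last point. Between these two last readings, twice the charge at the same loading reads as a power of 0.682 in the ratio, though the theta run stops at 8.00 h.

We can now draw ochre's curve of uncatalysed product, taking the theta rate for ochre. Its level is a share of 0.753 of the charge and its starting slope is 0.0948 h⁻¹. It reaches half its level at 5.50 h and bends over after that. At 0.833 d this curve gives 69.2%, against the gamma reading of 70.2%. The last gamma reading, 74.2%, is the number we commit to for ochre. We put down no number of our own for amber, green, violet or teal.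

The forecast gives amber 74.5%, green 76.5%, ochre 74.2%, violet 74% and teal 73.5%, with green highest: “Green's slow feed may starve the catalysed path early”.

The flasks give amber 68.6%, green 65.3%, ochre 73.6%, violet 71.3% and teal 65.6%, so ochre stands highest.

    catalyst intermediate A → free catalyst + target (k = 0.0100 s⁻¹)
    second substrate + free catalyst ⇌ catalyst intermediate B (K = 53000 M⁻¹, k = 0.940 M⁻¹ s⁻¹)
    catalyst intermediate B → free catalyst + second product (k = 0.00350 s⁻¹)
    starting material + free catalyst ⇌ catalyst intermediate A (K = 1400 M⁻¹, k = 0.790 M⁻¹ s⁻¹)
    starting material + target → side product (k = 3.50 × 10⁻⁴ M⁻¹ s⁻¹)
    starting material → decomposition product (k = 1.70 × 10⁻⁸ s⁻¹)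
    starting material → uncatalysed product (k = 2.90 × 10⁻⁵ s⁻¹)

Green's branching ratio comes out at 0.493, higher than the 0.329 read from gamma. The forecast expected green to rise in uncatalysed product, and green instead stands lowest. The neighbour flask is green with 0.025 M of starting material, equivalents and loading held. Raising green's ratio by the power 0.682 of the charge factor gives 0.921, hence a share of 52.1% for uncatalysed product. The neighbour flask ends at 51.3%.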